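Do not expect every complex that leaves the starting complex to wait as complex with one exchanged. That is impossible in ash: at 0.833 min, 26.0% has left and 13.9% stands, about half. Watch the fraction left, not the fraction made.

| flask | starting complex | incoming ligand | leaving ligand | remark | time |
|---|---|---|---|---|---|
| ash | 0.10 M | 0.10 M | 0.50 M | the very flask that is asked about, followed so far |  |
| maple | 0.20 M | 0.10 M | 0.50 M | run made earlier |  |
| flask | 0.10 M | 0.100 M | 0.500 M |  | 30 min |

| run | time / min | complex with one exchanged / % | starting complex / % |
|---|---|---|---|
| ash | 0.250 | 8.1 | 90.5 |
| ash | 0.833 | 13.9 | 74.0 |
| ash | 2.50 | 10.2 | 55.0 |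
| ash | 10.0 | 1.2 | 49.1 |
| maple | 0.250 | 8.7 | 89.7 |
| maple | 1.00 | 11.6 | 75.2 |
| maple | 5.00 | 5.4 | 67.1 |
| maple | 20.0 | 2.6 | 68.4 |

(scatter of a reading: 1 percentage point)



* when, up to 30 min, the flask holds most complex with one exchanged
* the amount of complex with one exchanged, in percent of the starting complex charged, at that time
* earliest time at which at least nineteen twentieths of that best amount are there, in min
* latest time at which they still are, in min

At the top of the curve, making equals using. Making goes with the starting complex left, using with the complex with one exchanged, and both ligand steps take the same incoming ligand. So read the ratio of the two amounts at each run's top reading: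

ash: 0.188; maple: 0.154; mean: 0.171

Call this mean the peak ratio: complex with one exchanged over starting complex left, at the highest point.

Turn the charge of starting complex first. By hand, twice the charge leaves less incoming ligand at the top, and the late fall in ash suggests a loss that goes on with little ligand, so expect a lower ratio. Maple's ratio does read lower than ash's, though its fraction left at the top reading is close, 75.2% against 74.0%. Ash's ratio rests on single readings with a scatter of 1 percentage point, so keep the mean, but as a rough figure that maple may pull down.

Turn the time next. The flask repeats ash's charges, so look near 0.833 min.

Turn the incoming ligand last. Both ligand steps slow together, but ash keeps losing complex with one exchanged, from 10.2% at 2.50 min to 1.2% at 10.0 min, while starting complex moves from 55.0% to 49.1%. Expect a lower ratio with less ligand; ash and maple share one ligand charge, so that charge is not varied between them.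

My reckoning for the flask:

best = peak ratio × fraction left = 12.7%

The forecast says 14.2% at 0.95 min, held from 0.65 min to 1.45 min, which is above my figure, because it chose to “interpolate its three points on log time”.

The flask peaks at 0.925 min with 12.1%, and the window asked for runs from 0.601 min to 1.43 min.

    complex with one exchanged + incoming ligand → leaving ligand + complex with two exchanged (k = 21.0 M⁻¹ min⁻¹)
    complex with three exchanged + incoming ligand → leaving ligand + complex with four exchanged (k = 2.30 M⁻¹ min⁻¹)
    complex with one exchanged → over-reaction product (k = 0.220 min⁻¹)
    complex with one exchanged ⇌ isomer of the product (K = 1.80, k = 0.160 min⁻¹)
    complex with two exchanged + incoming ligand → leaving ligand + complex with three exchanged (k = 12.0 M⁻¹ min⁻¹)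
    starting complex + incoming ligand → leaving ligand + complex with one exchanged (k = 4.70 M⁻¹ min⁻¹)

At 0.925 min the flask has 71.7% starting complex left, so its own ratio is 0.169. Now take the neighbour charged with 0.025 M incoming ligand, the limiting reagent, of which 0% remains at the end. There 81% starting complex remains, so the peak ratio asks for 13.8%, yet its best is 6.72%. Its ratio at the peak is at most 0.0830, about half the peak ratio.

The readings were computed with constants of no real substance; the scatter is artificial.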